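**Strategy**

Everything rests on an intramolecular Diels–Alder disconnection of the hydrindane (indane numbering; ring A atoms primed): its cyclohexane ring C3a–C4–C5–C6–C7–C7a is opened across C3a–C7a and C6–C7. The key step exploits that this ring carries bromine at C7 beside the methyl-bearing quaternary C7a and oxygen at C4 beside C3a: C7a=C7 becomes an (E)-bromoalkene dienophile, C3a–C6 a (Z)-2-silyloxydiene, joined by the tether C1–C3. One thermal cycloaddition of this acyclic triene, hung on a preformed ring A, closes both hydrindane rings and sets C3a, C7a and C7 from the single stereocenter C3. The ring A bromide is finished last by hydrogen-atom-transfer reduction of a bromoalkene.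

Key step: step 12

Assumption: the face selected by the CuBr–Josiphos catalyst (step 9) is assigned by analogy with simpler substrates; should it be opposite, the mirror-image ligand is used and nothing else changes. Step 2 is written for the enantiomer of the Ti(OiPr)4–BINOL catalyst that gives (4S)-3.

**Route**

Step 1
Reactants: 1 5,5-dimethylcyclohex-2-en-1-one
Product: 2 6,6-dimethylcyclohex-2-ene-1,4-dione
Conditions: Rh2(cap)4 (1 mol%), t-BuOOH (70% in water, 5 equiv), K2CO3 (0.5 equiv), CH2Cl2, 25–40 °C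
Reagents that add atoms: tert-butyl hydroperoxide CC(C)(C)OO
Why: Dirhodium caprolactamate-catalysed allylic C–H oxidation of an enone to an ene-1,4-dione attacks the only allylic methylene, C4, and forms no stereocenter.

Step 2
Reactants: 2 6,6-dimethylcyclohex-2-ene-1,4-dione
Product: 3 (4S)-4-hydroxy-6,6-dimethyl-4-(prop-2-en-1-yl)cyclohex-2-en-1-one
Conditions: Ti(OiPr)4 (30 mol%), BINOL (30 mol%) of the handedness that delivers (4S)-3, Sn(CH2CH=CH2)4 (1.5 equiv), i-PrOH (20 equiv), CH2Cl2, 23 °C
Reagents that add atoms: tetraallylstannane C=CC[Sn](CC=C)(CC=C)CC=C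
Why: Titanium–BINOL-catalysed asymmetric allylation of a ketone with tetraallylstannane, a reaction type that accepts cyclic conjugated enones, should attack only the C4 carbonyl because C1 is shielded by the quaternary C6, and the chiral titanium alkoxide tells the planar CH= arm from the CH2 arm and so sets the tertiary carbinol center (the later C1') by catalyst control.

Step 3
Reactants: 3 (4S)-4-hydroxy-6,6-dimethyl-4-(prop-2-en-1-yl)cyclohex-2-en-1-one
Product: 4 (4S)-6,6-dimethyl-4-(prop-2-en-1-yl)-4-[(triethylsilyl)oxy]cyclohex-2-en-1-one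
Conditions: Et3SiOTf (1.3 equiv), 2,6-lutidine (2 equiv), CH2Cl2, −78 to 0 °C
Reagents that add atoms: triethylsilyl trifluoromethanesulfonate CC[Si](CC)(CC)OS(=O)(=O)C(F)(F)F
Why: O-silylation of a hindered tertiary alcohol with a silyl triflate and a hindered base masks the hydroxyl for the hydride, Grignard and enolisation steps and does not touch the stereocenter.

Step 4
Reactants: 4 (4S)-6,6-dimethyl-4-(prop-2-en-1-yl)-4-[(triethylsilyl)oxy]cyclohex-2-en-1-one
Product: 6 (4R)-6,6-dimethyl-4-(prop-2-en-1-yl)-4-[(triethylsilyl)oxy]cyclohex-1-en-1-yl trifluoromethanesulfonate, via lithium enolate 5 (not isolated)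
Conditions: LiBH(s-Bu)3 (1.1 equiv), THF, −78 °C; then PhNTf2 (1.3 equiv), −78 to 0 °C
Reagents that add atoms: N-phenylbis(trifluoromethanesulfonimide) O=S(=O)(N(c1ccccc1)S(=O)(=O)C(F)(F)F)C(F)(F)F
Why: Reductive enolate triflation, in which the bulky borohydride adds 1,4 to the β-unsubstituted enone whose carbonyl is blocked by the adjacent quaternary carbon and the regiodefined enolate is trapped on oxygen, gives the enol triflate with the carbinol center unchanged (its descriptor becomes R only through the priority rules).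

Step 5
Reactants: 6 (4R)-6,6-dimethyl-4-(prop-2-en-1-yl)-4-[(triethylsilyl)oxy]cyclohex-1-en-1-yl trifluoromethanesulfonate
Product: 7 {[(1R)-4-bromo-5,5-dimethyl-1-(prop-2-en-1-yl)cyclohex-3-en-1-yl]oxy}triethylsilane
Conditions: Ni(cod)2 (10 mol%), LiBr (3 equiv), DMA/THF (1:3), 23 °C
Reagents that add atoms: lithium bromide [Li+].[Br-]
Why: Nickel-catalysed halogen exchange of an enol triflate (oxidative addition, triflate-for-bromide exchange at nickel, reductive elimination) gives the alkenyl bromide regiospecifically under conditions that leave the silyl ether and the terminal alkene alone.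

Step 6
Reactants: 7 {[(1R)-4-bromo-5,5-dimethyl-1-(prop-2-en-1-yl)cyclohex-3-en-1-yl]oxy}triethylsilane; 8 methyl acrylate
Product: 9 methyl (2E)-4-{(1R)-4-bromo-5,5-dimethyl-1-[(triethylsilyl)oxy]cyclohex-3-en-1-yl}but-2-enoate
Conditions: 8 (5 equiv), Hoveyda–Grubbs second-generation catalyst (5 mol%), CH2Cl2, 40 °C
Reagents that add atoms: none
Why: Olefin cross-metathesis of a terminal alkene with an acrylate is selective for the (E)-enoate, and the trisubstituted ring bromoalkene is too hindered and electron-poor to engage the ruthenium carbene.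

Step 7
Reactants: 10 but-3-yn-1-ol
Product: 12 (3E)-4-bromo-3-methylbut-3-en-1-ol, via alkenylalane 11 (not isolated)
Conditions: AlMe3 (3 equiv), Cp2ZrCl2 (0.25 equiv), CH2Cl2, 0 to 23 °C; then NBS (1.2 equiv), THF, −78 to 0 °C
Reagents that add atoms: trimethylaluminium C[Al](C)C; N-bromosuccinimide O=C1CCC(=O)N1Br
Why: Zirconium-catalysed carboalumination (Negishi carboalumination) adds methyl and aluminium syn across the alkyne with aluminium on the terminal carbon, and bromodealumination with retention then fixes the (E)-bromoalkene with bromine cis to the methyl group.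

Step 8
Reactants: 12 (3E)-4-bromo-3-methylbut-3-en-1-ol
Product: 13 (1E)-1,4-dibromo-2-methylbut-1-ene
Conditions: CBr4 (1.2 equiv), PPh3 (1.25 equiv), CH2Cl2, 0 °C
Reagents that add atoms: tetrabromomethane BrC(Br)(Br)Br
Why: The Appel reaction replaces the primary hydroxyl by SN2 attack of bromide on the alkoxyphosphonium ion and leaves the alkene geometry untouched.

Step 9
Reactants: 9 methyl (2E)-4-{(1R)-4-bromo-5,5-dimethyl-1-[(triethylsilyl)oxy]cyclohex-3-en-1-yl}but-2-enoate; 13 (1E)-1,4-dibromo-2-methylbut-1-ene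
Product: 15 methyl (3S,6E)-7-bromo-3-({(1R)-4-bromo-5,5-dimethyl-1-[(triethylsilyl)oxy]cyclohex-3-en-1-yl}methyl)-6-methylhept-6-enoate, via Grignard reagent 14 (not isolated)
Conditions: 13, Mg, Et2O, 23 °C; then 9, CuBr·SMe2 (5 mol%), (S)-1-[(RP)-2-(diphenylphosphino)ferrocenyl]ethyldicyclohexylphosphine (Josiphos ligand, 6 mol%), t-BuOMe, −75 °C; MeOH, aqueous NH4Cl
Reagents that add atoms: none
Why: Copper–Josiphos-catalysed asymmetric conjugate addition of a Grignard reagent to an α,β-unsaturated ester, for which magnesium is expected to insert only into the C(sp3)–Br bond of 13, delivers the alkyl group to one face of the (E)-enoate under catalyst control and so sets C3 as (S).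

Step 10
Reactants: 15 methyl (3S,6E)-7-bromo-3-({(1R)-4-bromo-5,5-dimethyl-1-[(triethylsilyl)oxy]cyclohex-3-en-1-yl}methyl)-6-methylhept-6-enoate
Product: 17 (5S,8E)-9-bromo-5-({(1R)-4-bromo-5,5-dimethyl-1-[(triethylsilyl)oxy]cyclohex-3-en-1-yl}methyl)-8-methylnona-1,8-dien-3-one, via Weinreb amide 16 (not isolated)
Conditions: MeNH(OMe)·HCl (1.5 equiv), i-PrMgCl (3 equiv), THF, −20 °C; then CH2=CHMgBr (3 equiv), −20 to 0 °C; inverse quench into cold 1 M HCl
Reagents that add atoms: vinylmagnesium bromide C=C[Mg]Br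
Why: The Weinreb ketone synthesis run in one flask, in which the magnesium amide of N,O-dimethylhydroxylamine converts the ester into the N-methoxy-N-methylamide and the chelated adduct of vinylmagnesium bromide releases the vinyl ketone only on acidic quench, stops at the enone and leaves C3 untouched.

Step 11
Reactants: 17 (5S,8E)-9-bromo-5-({(1R)-4-bromo-5,5-dimethyl-1-[(triethylsilyl)oxy]cyclohex-3-en-1-yl}methyl)-8-methylnona-1,8-dien-3-one
Product: 18 {[(3Z,5S,8E)-9-bromo-5-({(1R)-4-bromo-5,5-dimethyl-1-[(triethylsilyl)oxy]cyclohex-3-en-1-yl}methyl)-8-methylnona-1,3,8-trien-3-yl]oxy}(tert-butyl)dimethylsilane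
Conditions: t-BuMe2SiOTf (1.3 equiv), Et3N (2.5 equiv), CH2Cl2, −78 to 0 °C
Reagents that add atoms: tert-butyldimethylsilyl trifluoromethanesulfonate CC(C)(C)[Si](C)(C)OS(=O)(=O)C(F)(F)F
Why: Soft enolisation and O-silylation at the only enolisable position (C3a) gives the cross-conjugated 2-silyloxydiene, and the (Z)-enol ether (oxygen cis to C3) is expected as the usual outcome of silyl triflate–amine enolisation of alkyl ketones.

Step 12
Reactants: 18 {[(3Z,5S,8E)-9-bromo-5-({(1R)-4-bromo-5,5-dimethyl-1-[(triethylsilyl)oxy]cyclohex-3-en-1-yl}methyl)-8-methylnona-1,3,8-trien-3-yl]oxy}(tert-butyl)dimethylsilane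
Product: 19 {[(3S,3aS,7S,7aS)-7-bromo-3-({(1R)-4-bromo-5,5-dimethyl-1-[(triethylsilyl)oxy]cyclohex-3-en-1-yl}methyl)-7a-methyl-2,3,3a,6,7,7a-hexahydro-1H-inden-4-yl]oxy}(tert-butyl)dimethylsilane
Conditions: PhMe (0.01 M), BHT (0.1 equiv), N,O-bis(trimethylsilyl)acetamide (0.2 equiv), sealed tube, 200 °C
Reagents that add atoms: none
Why: Concerted but asynchronous thermal [4+2] cycloaddition (intramolecular Diels–Alder reaction) of a 1,6,8-nonatriene in which the three-carbon tether C1–C2–C3 links the diene terminus C3a to the dienophile carbon C7a; the closest known reaction type is the thermal cyclisation of 2-silyloxy nonatrienes onto unactivated alkenes, with the internal silyloxy group acting as a steric directing group. The cyclohexene ring C3a–C4–C5–C6–C7–C7a is closed as the cycloaddition ring itself through the new bonds C3a–C7a and C6–C7, and the cyclopentane is closed in the same event by the tether through C3a–C7a, so no ring of the skeleton is formed afterwards. C7 and C7a are set together by the (E)-geometry of the bromoalkene, since suprafacial addition keeps bromine cis to the angular methyl; the trans relation of C3a-H and C7a-CH3 comes from the transition state with the tether exo and methyl and bromine endo; C3a is set relative to C3 by allylic 1,3-strain, which holds H-3 in the diene plane beside the silyloxy group so that the dienophile arrives on the face opposite the ring A arm. The step needs trans- over cis-fusion and one diene face: the C4 silyloxy group should secure both, because the cis-fused transition state presses the tether against it, and the (Z)-enol ether geometry keeps the tether outside so that the s-cis diene is reachable. It also needs chemoselectivity over the ring A bromoalkene, which is expected because that alkene would have to form a bond at C4', a carbon bearing bromine next to the quaternary C3'. The main risk is the low dienophilicity of a trisubstituted bromoalkene, which is why high dilution, a radical inhibitor and an acid scavenger at 200 °C are specified.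

Step 13
Reactants: 19 {[(3S,3aS,7S,7aS)-7-bromo-3-({(1R)-4-bromo-5,5-dimethyl-1-[(triethylsilyl)oxy]cyclohex-3-en-1-yl}methyl)-7a-methyl-2,3,3a,6,7,7a-hexahydro-1H-inden-4-yl]oxy}(tert-butyl)dimethylsilane
Product: 20 (3S,3aS,7S,7aS)-7-bromo-3-{[(1R)-4-bromo-1-hydroxy-5,5-dimethylcyclohex-3-en-1-yl]methyl}-7a-methyloctahydro-4H-inden-4-one
Conditions: HF·pyridine, pyridine, THF, 0 to 23 °C
Reagents that add atoms: none
Why: Fluoride-induced desilylation cleaves the enol ether, whose protonation at C5 gives the C4 ketone without touching C3a, and the tertiary triethylsilyl ether in one operation, and the buffered medium should avoid epimerisation of the trans ring fusion.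

Step 14
Reactants: 20 (3S,3aS,7S,7aS)-7-bromo-3-{[(1R)-4-bromo-1-hydroxy-5,5-dimethylcyclohex-3-en-1-yl]methyl}-7a-methyloctahydro-4H-inden-4-one
Product: 21 (3S,3aS,4R,7S,7aS)-7-bromo-3-{[(1R)-4-bromo-1-hydroxy-5,5-dimethylcyclohex-3-en-1-yl]methyl}-4,7a-dimethyloctahydro-1H-inden-4-ol
Conditions: MeMgBr (4 equiv), CeCl3 (4 equiv), THF, −78 °C
Reagents that add atoms: methylmagnesium bromide C[Mg]Br
Why: Organocerium 1,2-addition is non-basic enough to spare C3a, and the methyl group should enter equatorially from the α face because the axial β trajectory is blocked by the syn-axial C7a methyl, which gives the axial β hydroxyl and (R)-C4.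

Step 15
Reactants: 21 (3S,3aS,4R,7S,7aS)-7-bromo-3-{[(1R)-4-bromo-1-hydroxy-5,5-dimethylcyclohex-3-en-1-yl]methyl}-4,7a-dimethyloctahydro-1H-inden-4-ol
Product: 22 (3S,3aS,4R,7S,7aS)-7-bromo-3-{[(1S,4S)-4-bromo-1-hydroxy-3,3-dimethylcyclohexyl]methyl}-4,7a-dimethyloctahydro-1H-inden-4-ol (CNP0166978.1)
Conditions: Mn(dpm)3 (10 mol%), PhSiH3 (2 equiv), t-BuOOH (1.5 equiv), i-PrOH, 23 °C
Reagents that add atoms: none
Why: Manganese-hydride hydrogen-atom-transfer hydrogenation, a reaction type known to reduce haloalkenes without loss of halogen, places H• on C5', and the resulting α-bromo radical at C4' should take its hydrogen along the axial trajectory anti to the axial C3' methyl in the chair biased by the equatorial C1' arm, which leaves bromine equatorial and cis to the C1' hydroxyl, the (S)-configuration at C4'.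

**Compound list**

1 | 5,5-dimethylcyclohex-2-en-1-one | O=C1C=CCC(C)(C)C1 | starting material
2 | 6,6-dimethylcyclohex-2-ene-1,4-dione | CC1(C)CC(=O)C=CC1=O | intermediate
3 | (4S)-4-hydroxy-6,6-dimethyl-4-(prop-2-en-1-yl)cyclohex-2-en-1-one | CC1(C)C[C@@](O)(CC=C)C=CC1=O | intermediate
4 | (4S)-6,6-dimethyl-4-(prop-2-en-1-yl)-4-[(triethylsilyl)oxy]cyclohex-2-en-1-one | CC1(C)C[C@@](O[Si](CC)(CC)CC)(CC=C)C=CC1=O | intermediate
5 | lithium (4R)-6,6-dimethyl-4-(prop-2-en-1-yl)-4-[(triethylsilyl)oxy]cyclohex-1-en-1-olate | CC1(C)C[C@@](O[Si](CC)(CC)CC)(CC=C)CC=C1O[Li] | intermediate (not isolated)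
6 | (4R)-6,6-dimethyl-4-(prop-2-en-1-yl)-4-[(triethylsilyl)oxy]cyclohex-1-en-1-yl trifluoromethanesulfonate | CC1(C)C[C@@](O[Si](CC)(CC)CC)(CC=C)CC=C1OS(=O)(=O)C(F)(F)F | intermediate
7 | {[(1R)-4-bromo-5,5-dimethyl-1-(prop-2-en-1-yl)cyclohex-3-en-1-yl]oxy}triethylsilane | CC1(C)C[C@@](O[Si](CC)(CC)CC)(CC=C)CC=C1Br | intermediate
8 | methyl acrylate | C=CC(=O)OC | starting material
9 | methyl (2E)-4-{(1R)-4-bromo-5,5-dimethyl-1-[(triethylsilyl)oxy]cyclohex-3-en-1-yl}but-2-enoate | CC1(C)C[C@@](O[Si](CC)(CC)CC)(C/C=C/C(=O)OC)CC=C1Br | intermediate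
10 | but-3-yn-1-ol | C#CCCO | starting material
11 | {(1E)-4-[(dimethylalumanyl)oxy]-2-methylbut-1-en-1-yl}dimethylalumane | C[Al](C)/C=C(\C)CCO[Al](C)C | intermediate (not isolated)
12 | (3E)-4-bromo-3-methylbut-3-en-1-ol | OCC/C(C)=C/Br | intermediate
13 | (1E)-1,4-dibromo-2-methylbut-1-ene | BrCC/C(C)=C/Br | intermediate
14 | [(3E)-4-bromo-3-methylbut-3-en-1-yl]magnesium bromide | Br[Mg]CC/C(C)=C/Br | intermediate (not isolated)
15 | methyl (3S,6E)-7-bromo-3-({(1R)-4-bromo-5,5-dimethyl-1-[(triethylsilyl)oxy]cyclohex-3-en-1-yl}methyl)-6-methylhept-6-enoate | CC1(C)C[C@@](O[Si](CC)(CC)CC)(C[C@@H](CC(=O)OC)CC/C(C)=C/Br)CC=C1Br | intermediate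
16 | (3S,6E)-7-bromo-3-({(1R)-4-bromo-5,5-dimethyl-1-[(triethylsilyl)oxy]cyclohex-3-en-1-yl}methyl)-N-methoxy-N,6-dimethylhept-6-enamide | CC1(C)C[C@@](O[Si](CC)(CC)CC)(C[C@@H](CC(=O)N(C)OC)CC/C(C)=C/Br)CC=C1Br | intermediate (not isolated)
17 | (5S,8E)-9-bromo-5-({(1R)-4-bromo-5,5-dimethyl-1-[(triethylsilyl)oxy]cyclohex-3-en-1-yl}methyl)-8-methylnona-1,8-dien-3-one | CC1(C)C[C@@](O[Si](CC)(CC)CC)(C[C@@H](CC(=O)C=C)CC/C(C)=C/Br)CC=C1Br | intermediate
18 | {[(3Z,5S,8E)-9-bromo-5-({(1R)-4-bromo-5,5-dimethyl-1-[(triethylsilyl)oxy]cyclohex-3-en-1-yl}methyl)-8-methylnona-1,3,8-trien-3-yl]oxy}(tert-butyl)dimethylsilane | CC1(C)C[C@@](O[Si](CC)(CC)CC)(C[C@@H](/C=C(\O[Si](C)(C)C(C)(C)C)C=C)CC/C(C)=C/Br)CC=C1Br | intermediate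
19 | {[(3S,3aS,7S,7aS)-7-bromo-3-({(1R)-4-bromo-5,5-dimethyl-1-[(triethylsilyl)oxy]cyclohex-3-en-1-yl}methyl)-7a-methyl-2,3,3a,6,7,7a-hexahydro-1H-inden-4-yl]oxy}(tert-butyl)dimethylsilane | CC1(C)C[C@@](O[Si](CC)(CC)CC)(C[C@@H]2CC[C@]3(C)[C@@H](Br)CC=C(O[Si](C)(C)C(C)(C)C)[C@@H]23)CC=C1Br | intermediate
20 | (3S,3aS,7S,7aS)-7-bromo-3-{[(1R)-4-bromo-1-hydroxy-5,5-dimethylcyclohex-3-en-1-yl]methyl}-7a-methyloctahydro-4H-inden-4-one | CC1(C)C[C@@](O)(C[C@@H]2CC[C@]3(C)[C@@H](Br)CCC(=O)[C@@H]23)CC=C1Br | intermediate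
21 | (3S,3aS,4R,7S,7aS)-7-bromo-3-{[(1R)-4-bromo-1-hydroxy-5,5-dimethylcyclohex-3-en-1-yl]methyl}-4,7a-dimethyloctahydro-1H-inden-4-ol | CC1(C)C[C@@](O)(C[C@@H]2CC[C@]3(C)[C@@H](Br)CC[C@@](C)(O)[C@@H]23)CC=C1Br | intermediate
22 | (3S,3aS,4R,7S,7aS)-7-bromo-3-{[(1S,4S)-4-bromo-1-hydroxy-3,3-dimethylcyclohexyl]methyl}-4,7a-dimethyloctahydro-1H-inden-4-ol | CC1(C)C[C@@](O)(C[C@@H]2CC[C@]3(C)[C@@H](Br)CC[C@@](C)(O)[C@@H]23)CC[C@@H]1Br | target

**Step count**

Total: 15 steps. Longest linear sequence: 13 steps (steps 1–6 and 9–15, from 1).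

**The three steps most likely to fail**

Step 12 (key cycloaddition). The addition to the unactivated, trisubstituted bromoalkene may be too slow, so that thermal desilylation or polymerisation of the dienol ether competes and the trans/cis ratio drifts. The fallback sets out from 9 and comes back to the route at 22. It activates the dienophile as a nitroalkene and brings in the C7 bromine the way the ring A bromine is brought in.
- Enoate 9 receives, under the catalyst of step 9, (3-methylbut-3-en-1-yl)magnesium bromide F1, made from 4-bromo-2-methylbut-1-ene and Mg, to give the isopropenyl ester F2.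
- The one-flask sequence of step 10 gives, through the Weinreb amide F3, the vinyl ketone F4.
- Radical nitration of the 1,1-disubstituted alkene with AgNO2 and TEMPO gives the (E)-nitroalkene F5.
- Silylation as in step 11 gives the nitro dienol ether F6, which should cyclise between 23 and 80 °C with the nitro group endo, hence trans-fused, to the nitro cycloadduct F7.
- HF·pyridine then gives the nitro ketone F8, and MeMgBr/CeCl3 the nitro diol F9.
- A Nef reaction (NaOMe, then buffered aqueous TiCl3) gives the C7 ketone F10.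
- KN(SiMe3)2 with PhNTf2 gives the C6=C7 enol triflate F11, and Ni(cod)2 with LiBr the bis(bromoalkene) F12.
- Both bromoalkenes of F12 are reduced together under the conditions of step 15, the C7 radical taking hydrogen anti to the angular methyl, to give 22.

Step 15 (hydrogen-atom-transfer reduction). Hydrogen may be delivered to the α-bromo radical from the equatorial side, which loses facial control at C4', or the C–Br bond may be reduced. The fallback sets out from 21 and comes back at 22. The stepwise radical reduction is replaced by concerted syn transfer of both hydrogens from diimide (2-nitrobenzenesulfonyl hydrazide, Et3N, CH2Cl2, large excess). Diimide reduces haloalkenes with retention of the halogen and must approach the ring A face opposite the axial C3' methyl and the axial C1' oxygen. No new compound is formed.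

Step 9 (asymmetric conjugate addition). The bulky silyloxy-bearing quaternary center next to the enoate may erode the facial control of the catalyst, and the magnesium insertion may be incompletely selective. The fallback sets out from 7 and comes back at 16; it uses auxiliary control instead of catalyst control.
- Cross-metathesis of 7 with (R)-3-acryloyl-4-phenyloxazolidin-2-one gives the N-enoyl oxazolidinone F13.
- The organocopper reagent from Grignard reagent 14 and CuBr·SMe2 adds to the chelated s-cis imide anti to the phenyl group to give the conjugate adduct F14.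
- AlMe3 with MeNH(OMe)·HCl cleaves the auxiliary to give Weinreb amide 16, now isolated, which is taken on with CH2=CHMgBr as in step 10.

Further compounds
F1 | step 12 | (3-methylbut-3-en-1-yl)magnesium bromide | Br[Mg]CCC(C)=C
F2 | step 12 | isopropenyl ester: methyl (3S)-3-({(1R)-4-bromo-5,5-dimethyl-1-[(triethylsilyl)oxy]cyclohex-3-en-1-yl}methyl)-6-methylhept-6-enoate | CC1(C)C[C@@](O[Si](CC)(CC)CC)(C[C@@H](CC(=O)OC)CCC(C)=C)CC=C1Br
F3 | step 12 | Weinreb amide: (3S)-3-({(1R)-4-bromo-5,5-dimethyl-1-[(triethylsilyl)oxy]cyclohex-3-en-1-yl}methyl)-N-methoxy-N,6-dimethylhept-6-enamide | CC1(C)C[C@@](O[Si](CC)(CC)CC)(C[C@@H](CC(=O)N(C)OC)CCC(C)=C)CC=C1Br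
F4 | step 12 | vinyl ketone: (5S)-5-({(1R)-4-bromo-5,5-dimethyl-1-[(triethylsilyl)oxy]cyclohex-3-en-1-yl}methyl)-8-methylnona-1,8-dien-3-one | CC1(C)C[C@@](O[Si](CC)(CC)CC)(C[C@@H](CC(=O)C=C)CCC(C)=C)CC=C1Br
F5 | step 12 | (E)-nitroalkene: (5S,8E)-5-({(1R)-4-bromo-5,5-dimethyl-1-[(triethylsilyl)oxy]cyclohex-3-en-1-yl}methyl)-8-methyl-9-nitronona-1,8-dien-3-one | CC1(C)C[C@@](O[Si](CC)(CC)CC)(C[C@@H](CC(=O)C=C)CC/C(C)=C/[N+](=O)[O-])CC=C1Br
F6 | step 12 | nitro dienol ether: (3Z)-tert-butyldimethylsilyl dienol ether of F5 | CC1(C)C[C@@](O[Si](CC)(CC)CC)(C[C@@H](/C=C(\O[Si](C)(C)C(C)(C)C)C=C)CC/C(C)=C/[N+](=O)[O-])CC=C1Br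
F7 | step 12 | nitro cycloadduct: 19 with a nitro group in place of the C7 bromine | CC1(C)C[C@@](O[Si](CC)(CC)CC)(C[C@@H]2CC[C@]3(C)[C@@H]([N+](=O)[O-])CC=C(O[Si](C)(C)C(C)(C)C)[C@@H]23)CC=C1Br
F8 | step 12 | nitro ketone: 20 with a nitro group in place of the C7 bromine | CC1(C)C[C@@](O)(C[C@@H]2CC[C@]3(C)[C@@H]([N+](=O)[O-])CCC(=O)[C@@H]23)CC=C1Br
F9 | step 12 | nitro diol: 21 with a nitro group in place of the C7 bromine | CC1(C)C[C@@](O)(C[C@@H]2CC[C@]3(C)[C@@H]([N+](=O)[O-])CC[C@@](C)(O)[C@@H]23)CC=C1Br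
F10 | step 12 | C7 ketone: 21 with a carbonyl at C7 in place of CHBr | CC1(C)C[C@@](O)(C[C@@H]2CC[C@]3(C)C(=O)CC[C@@](C)(O)[C@@H]23)CC=C1Br
F11 | step 12 | C6=C7 enol triflate of F10 | CC1(C)C[C@@](O)(C[C@@H]2CC[C@]3(C)C(OS(=O)(=O)C(F)(F)F)=CC[C@@](C)(O)[C@@H]23)CC=C1Br
F12 | step 12 | bis(bromoalkene): 21 with a C6=C7 double bond bearing bromine at C7 | CC1(C)C[C@@](O)(C[C@@H]2CC[C@]3(C)C(Br)=CC[C@@](C)(O)[C@@H]23)CC=C1Br
F0 | step 15 | none | none
F13 | step 9 | N-enoyl oxazolidinone: (4R)-3-[(2E)-4-{(1R)-4-bromo-5,5-dimethyl-1-[(triethylsilyl)oxy]cyclohex-3-en-1-yl}but-2-enoyl]-4-phenyl-1,3-oxazolidin-2-one | CC1(C)C[C@@](O[Si](CC)(CC)CC)(C/C=C/C(=O)N2[C@H](c3ccccc3)COC2=O)CC=C1Br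
F14 | step 9 | conjugate adduct: (4R)-3-[(3S,6E)-7-bromo-3-({(1R)-4-bromo-5,5-dimethyl-1-[(triethylsilyl)oxy]cyclohex-3-en-1-yl}methyl)-6-methylhept-6-enoyl]-4-phenyl-1,3-oxazolidin-2-one | CC1(C)C[C@@](O[Si](CC)(CC)CC)(C[C@@H](CC(=O)N2[C@H](c3ccccc3)COC2=O)CC/C(C)=C/Br)CC=C1Br
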